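The tetrasubstituted butenolide alkene C7=C11 carries the allylic oxygen on C13 and faces the oxygenated C1 across the ten-membered ring (C1 to C10). A bond C1-C7 plus an oxygen bridge C11-O-C13 converts this pattern into the array O-C1-C7-C11(O)-C13 of a 5/7 bicycle (cyclopentane C1, C10, C9, C8, C7; cycloheptene C1 to C7).
Late disconnections: the C1 carbinol comes from the C1 enone by reagent-controlled reduction, and both acetates come from the 8,13-diol. The ten-membered ring comes from Grob-type cleavage of the temporary C1-C7 bond of a trans-fused hydroazulenol that bears an 11,13-epoxy-6,12-lactone.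
Precursor: the oxirane comes from the alpha-methylene lactone, and the lactone from a C6 ketone by C1-OH-directed reduction and lactonisation. C4=C5 is made by ring-closing metathesis, C1-C2 by organocerium addition, C10=C14 and C11=C13 by Mannich methylenation, and quaternary C7 by alkylation then aldol addition on (R)-4-silyloxycyclopentenone.
Order of rings: cyclopentane (starting material), cycloheptene, gamma-lactone, oxirane. The key step then merges the two carbocycles into the ten-membered ring and opens the oxirane.
Key step: step 14

Numbering: germacrane numbering (C1 to C15) is used for all intermediates. "Top" is the cyclopentane face that carries C6 on C7. "Bottom" is the face that carries C11 on C7 and the C8 silyloxy group.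
Assumption: the aldol step may give both C6 epimers. The epimer expected from a chair transition state (6S) is drawn for 5 to 16, and either epimer converges at 17.

Step 1
Reactants: 1 (R)-4-(tert-butyldimethylsilyloxy)cyclopent-2-enone; 2 tert-butyl bromoacetate
Product: 3 tert-butyl 2-[(1R,5S)-5-(tert-butyldimethylsilyloxy)-2-oxocyclopent-3-en-1-yl]acetate (C11 chain trans to O8)
Conditions: LiN(i-Pr)2, THF, -78 °C; 2, DMPU, -78 to -40 °C
Reagents that add atoms: none
Why: Kinetic deprotonation gives the cross-conjugated alpha-prime lithium enolate, which does not expel the C8 silanolate because that would produce an antiaromatic cyclopentadienone, and enolate alkylation (SN2) by the activated bromide occurs anti to the silyloxy group to give the trans product, whose C7 configuration is provisional since C7 is planarised again in step 2.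

Step 2
Reactants: 3 alkylated enone; 4 acrolein
Product: 5 tert-butyl 2-{(1R,5S)-5-(tert-butyldimethylsilyloxy)-1-[(1S)-1-hydroxyprop-2-enyl]-2-oxocyclopent-3-en-1-yl}acetate (quaternary C7: C6 top, C11 bottom)
Conditions: LiN(i-Pr)2, THF, -78 °C; 4, -78 °C; AcOH, -78 °C
Reagents that add atoms: none
Why: Lithium enolate aldol addition: the ketone alpha-prime proton at C7 is removed faster than the alpha protons of the hindered tert-butyl ester, acrolein adds 1,2 at low temperature on the enolate face anti to the C8 silyloxy group and thereby sets quaternary C7, a chair Zimmerman-Traxler transition state should favour the 6S carbinol drawn, and the C6 configuration is of no consequence because it is erased in step 9 and reset in step 10.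

Step 3
Reactants: 5 aldol adduct
Product: 6 C6 triethylsilyl ether of 5
Conditions: Et3SiOTf, 2,6-lutidine, CH2Cl2, -78 to 0 °C
Reagents that add atoms: triethylsilyl triflate, CC[Si](CC)(CC)OS(=O)(=O)C(F)(F)F
Why: Silyl ether formation under non-basic conditions blocks retro-aldol cleavage of the hindered beta-hydroxy ketone, adds bulk to the top-face substituent for step 6, and gives a group that can later be removed in the presence of the C8 tert-butyldimethylsilyl ether; no stereocentre is touched.

Step 4
Reactants: 6 silylated enone
Product: 7 cyclopentanone (C9-C10 saturated; C6, C7, C8 unchanged)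
Conditions: Cu(OAc)2·H2O (5 mol %), 1,2-bis(diphenylphosphino)benzene (5 mol %), (EtO)2MeSiH, t-BuOH, toluene, rt
Reagents that add atoms: none
Why: Copper hydride (CuH) catalysed conjugate reduction is selective for the enone over the isolated vinyl group and the ester, the copper enolate at C10 has no beta leaving group and is protonated by t-BuOH, and no stereocentre is formed.

Step 5
Reactants: 7 cyclopentanone
Product: 10 C10-methylene cyclopentanone (exocyclic enone C1=O/C10=C14), via Mannich base 8 (not isolated), via methiodide 9 (not isolated)
Conditions: LiN(SiMe3)2, THF, -78 °C; CH2=NMe2+ I-, -78 °C to rt; MeI, Et2O, rt; aq NaHCO3, CH2Cl2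
Reagents that add atoms: Eschenmoser's salt, C=[N+](C)C.[I-]; iodomethane, CI (into 9 only)
Why: Alpha-methylenation by Mannich reaction of the lithium enolate with Eschenmoser's salt, N-methylation and base-induced beta-elimination is regiospecific because C7 is quaternary and C10 is the only enolisable position of the ketone, and the transient C10 stereocentre disappears in the elimination.

Step 6
Reactants: 10 exocyclic enone; 11 4-bromo-2-methylbut-1-ene
Product: 14 tertiary allylic alcohol (O1 top and cis to C6; chain C2-C3-C4 bottom and cis to C11 and O8), via Grignard reagent 12 (not isolated), via organocerium reagent 13 (not isolated)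
Conditions: 11, Mg, THF, rt; CeCl3 (anhydrous), THF, -78 °C; 10, -78 °C; aq NH4Cl
Reagents that add atoms: magnesium, [Mg] (into 12 only); cerium trichloride, [Ce+3].[Cl-].[Cl-].[Cl-] (into 13 only)
Why: Organocerium 1,2-addition: the weakly basic and oxophilic cerium reagent adds to the carbonyl carbon of the exocyclic enone instead of C14 and leaves the tert-butyl ester untouched at low temperature, and it approaches C1 from the bottom face, anti to the branched CH(OSiEt3)CH=CH2 group on the neighbouring quaternary C7, which places O1 on the top face (trans to C11) and C2 on the bottom face.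

Step 7
Reactants: 14 tertiary alcohol
Product: 15 trans-fused hydroazulenol (bicyclo[5.3.0]decene with cis C4=C5, C6 OSiEt3, C7 CH2CO2t-Bu, C8 OTBS, C10 methylene)
Conditions: second-generation Grubbs catalyst RuCl2(=CHPh)(PCy3)(H2IMes) (5 mol %), CH2Cl2 (2 mM), reflux
Reagents that add atoms: none
Why: Ring-closing metathesis: the ruthenium carbene loads on the monosubstituted C5 vinyl group and closes the seven-membered ring on the 1,1-disubstituted C4 alkene, C4=C5 can only be cis in this ring size, the C10 methylene cannot compete because closure onto it would need a bridgehead alkene, and the trans ring fusion follows from the C1 and C7 configurations already present.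

Step 8
Reactants: 15 bicyclic silyl ether
Product: 16 C6 allylic alcohol
Conditions: HF·pyridine, pyridine, THF, 0 °C
Reagents that add atoms: none
Why: Fluoride-mediated desilylation under buffered conditions distinguishes the triethylsilyl ether from the much slower reacting neopentylic tert-butyldimethylsilyl ether at C8 and is mild enough for the tertiary allylic alcohol.

Step 9
Reactants: 16 allylic alcohol
Product: 17 C6 cycloheptenone (beta-hydroxy ketone C1-OH/C6=O)
Conditions: Dess-Martin periodinane, CH2Cl2, 0 °C to rt
Reagents that add atoms: none
Why: Dess-Martin oxidation of the secondary allylic alcohol under neutral conditions gives the cycloheptenone without retro-aldol opening of the beta-hydroxy ketone, leaves the tertiary alcohol untouched and removes the C6 stereocentre so that both aldol epimers converge.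

Step 10
Reactants: 17 enone
Product: 18 1,3-anti diol (6R; O6 on the seven-membered-ring face that carries C11 and opposite to O1)
Conditions: Me4NBH(OAc)3, MeCN/AcOH, -30 °C
Reagents that add atoms: none
Why: Hydroxyl-directed Evans-Saksena reduction: exchange of acetate for the C1 hydroxyl ties the borohydride to O1, which lies close to C6 (both on the top face of the cyclopentane), hydride is delivered intramolecularly and 1,2-selectively to the carbonyl face turned toward O1, and the 1,3-anti diol results with O6 cis to the C11 chain.

Step 11
Reactants: 18 diol ester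
Product: 19 tricyclic 6,12-lactone (cis-fused to the cycloheptene and spiro to the cyclopentane at C7)
Conditions: KOt-Bu (20 mol %), THF, 0 °C to rt
Reagents that add atoms: none
Why: Base-catalysed lactonisation (intramolecular transesterification, 5-exo-trig): only the C6 alkoxide is cis to the C11 acetate arm, whereas O1 is trans to it and cannot reach C12, so the cis-fused lactone forms with retention at C6 and tert-butoxide is regenerated.

Step 12
Reactants: 19 lactone
Product: 22 alpha-methylene lactone (C11=C13), via lactone Mannich base 20 (not isolated), via lactone methiodide 21 (not isolated)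
Conditions: LiN(i-Pr)2 (2.3 equiv), THF, -78 °C; CH2=NMe2+ I-, -78 °C to rt; MeI, MeOH, rt; aq NaHCO3, CH2Cl2
Reagents that add atoms: Eschenmoser's salt, C=[N+](C)C.[I-]; iodomethane, CI (into 21 only)
Why: Alpha-methylenation of the lactone by the Mannich, quaternisation and elimination sequence: the second equivalent of base forms the lactone enolate at C11 after the C1 alkoxide, the small iminium ion can reach the neopentylic C11, and the transient C11 stereocentre is lost in the elimination.

Step 13
Reactants: 22 alpha-methylene lactone
Product: 23 trans-fused hydroazulenol with 11,13-epoxy-6,12-lactone (oxirane oxygen on the lactone face syn to C8 and H6, anti to C1)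
Conditions: t-BuOOH (3 equiv, anhydrous, toluene), n-BuLi (1.1 equiv), THF, -78 to -20 °C
Reagents that add atoms: tert-butyl hydroperoxide, CC(C)(C)OO
Why: Nucleophilic (Weitz-Scheffer type) epoxidation with lithium tert-butyl peroxide attacks only the electron-poor C11=C13 bond and not C4=C5 or C10=C14; ring closure of the peroxy enolate should occur on the convex face of the cis-fused lactone, because on the other face the new C11-O bond would eclipse C7-C1 and run into C2 and C3 of the boat-like cycloheptene, which sets C11 with the oxirane oxygen anti to C1; and the excess hydroperoxide keeps the medium too weakly basic to deprotonate the C1 hydroxyl.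

Step 14
Reactants: 23 epoxy lactone hydroazulenol
Product: 24 8alpha-(tert-butyldimethylsilyloxy)-13-hydroxy-1-oxogermacra-4,7(11),10(14)-trien-6alpha,12-olide
Conditions: KN(SiMe3)2 (1.05 equiv), THF, -78 to -30 °C; AcOH, -78 °C
Reagents that add atoms: none
Why: Proposed new method: KN(SiMe3)2 removes the C1 hydroxyl proton and, in one concerted heterolytic event, an oxygen lone pair builds C1=O, the C1-C7 sigma pair becomes the C7=C11 pi bond and C11 releases the oxirane oxygen, which remains on C13 as the alkoxide until the acid quench. The closest known reaction type is the epoxy-alcohol (Grob-type) fragmentation of fused bicyclic gamma-hydroxy epoxides to medium-ring ketones carrying an allylic alcohol; untested is an oxirane carbon that is alpha to a lactone carbonyl, which should lower the barrier because the alkene is born in conjugation with C12=O and because the crowded 5/7/5 array and the three-membered ring are unloaded together. Mode of ring formation: no sigma bond closes the macrocycle, the perimeter of the bicyclo[5.3.0]decene becomes the ten-membered ring when the zero-atom bridge C1-C7 is cut (ring merger). No stereocentre is created: C1, C7 and C11 become trigonal, C6 and C8 are spectators, and C4=C5 keeps the cis geometry fixed in the seven-membered ring. The selectivity required is cleavage of C1-C7 alone, and it is secured because only O1 can become an alkoxide (O8 is silylated, O6 acylated), because the lactone ring holds the C11-O bond on the face opposite to C1 so that models of the boat-like cycloheptene put the C1-C7-C11-O dihedral angle close to anti-periplanar while C7-C8 is gauche to that bond, and because in the trans-fused bicycle O1 is anti to C11 and can reach neither C12 nor C13. One equivalent of base, low temperature and a cold AcOH quench keep the C13 alkoxide from abstracting H6 or H2 of the product.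

Step 15
Reactants: 24 silyl ether
Product: 25 8alpha,13-dihydroxy-1-oxogermacra-4,7(11),10(14)-trien-6alpha,12-olide
Conditions: HF·pyridine, pyridine, THF, 0 °C to rt
Reagents that add atoms: none
Why: Acidic fluoride cleaves the now allylic and unhindered C8 silyl ether without the basic conditions that would deprotonate C6-H of the butenolide or add to the enone.

Step 16
Reactants: 25 diol
Product: 26 8alpha,13-diacetoxy-1-oxogermacra-4,7(11),10(14)-trien-6alpha,12-olide
Conditions: Ac2O, pyridine, DMAP (cat.), CH2Cl2, 0 °C
Reagents that add atoms: acetic anhydride, CC(=O)OC(C)=O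
Why: Standard acylation with nucleophilic catalysis by DMAP esterifies the primary C13 and secondary C8 hydroxyls, drains any transannular C8-O/C1 hemiketal through the open form, and is mild enough not to trigger elimination of the C13 acetate.

Step 17
Reactants: 26 diacetate enone
Product: 27 8alpha,13-diacetoxy-1alpha-hydroxygermacra-4,7(11),10(14)-trien-6alpha,12-olide (1S,6R,8S; target)
Conditions: (R)-2-methyl-CBS-oxazaborolidine (0.5 equiv), catecholborane, toluene, -78 °C
Reagents that add atoms: none
Why: Corey-Bakshi-Shibata reduction: the oxazaborolidine-catecholborane complex reduces the enone 1,2-selectively at low temperature without touching butenolide, acetates or alkenes, the branched alkenyl carbon C10 acts as the large and the C2 methylene as the small substituent, so the R catalyst should deliver hydride to give the 1S (1 alpha) alcohol under reagent control.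

Compound list
1 | (R)-4-(tert-butyldimethylsilyloxy)cyclopent-2-enone | O=C1C=C[C@H](O[Si](C)(C)C(C)(C)C)C1 | starting material
2 | tert-butyl bromoacetate | CC(C)(C)OC(=O)CBr | starting material
3 | trans-5-(tert-butoxycarbonylmethyl)-4-silyloxycyclopentenone | O=C1C=C[C@H](O[Si](C)(C)C(C)(C)C)[C@H]1CC(=O)OC(C)(C)C | intermediate
4 | acrolein | C=CC=O | starting material
5 | aldol adduct with quaternary C7 (6S drawn) | O=C1C=C[C@H](O[Si](C)(C)C(C)(C)C)[C@@]1(CC(=O)OC(C)(C)C)[C@@H](O)C=C | intermediate
6 | C6 triethylsilyl ether | O=C1C=C[C@H](O[Si](C)(C)C(C)(C)C)[C@@]1(CC(=O)OC(C)(C)C)[C@@H](O[Si](CC)(CC)CC)C=C | intermediate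
7 | saturated cyclopentanone | O=C1CC[C@H](O[Si](C)(C)C(C)(C)C)[C@@]1(CC(=O)OC(C)(C)C)[C@@H](O[Si](CC)(CC)CC)C=C | intermediate
8 | C10 Mannich base (C10 epimers) | O=C1C(CN(C)C)C[C@H](O[Si](C)(C)C(C)(C)C)[C@@]1(CC(=O)OC(C)(C)C)[C@@H](O[Si](CC)(CC)CC)C=C | intermediate
9 | C10 trimethylammoniomethyl ketone iodide | O=C1C(C[N+](C)(C)C)C[C@H](O[Si](C)(C)C(C)(C)C)[C@@]1(CC(=O)OC(C)(C)C)[C@@H](O[Si](CC)(CC)CC)C=C.[I-] | intermediate
10 | C10-methylene cyclopentanone | O=C1C(=C)C[C@H](O[Si](C)(C)C(C)(C)C)[C@@]1(CC(=O)OC(C)(C)C)[C@@H](O[Si](CC)(CC)CC)C=C | intermediate
11 | 4-bromo-2-methylbut-1-ene | C=C(C)CCBr | starting material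
12 | (3-methylbut-3-enyl)magnesium bromide | C=C(C)CC[Mg]Br | intermediate
13 | dichloro(3-methylbut-3-enyl)cerium | C=C(C)CC[Ce](Cl)Cl | intermediate
14 | tertiary allylic alcohol, O1 top, C2 bottom | C=C1C[C@H](O[Si](C)(C)C(C)(C)C)[C@@](CC(=O)OC(C)(C)C)([C@@H](O[Si](CC)(CC)CC)C=C)[C@]1(O)CCC(C)=C | intermediate
15 | trans-fused hydroazulenol, C6 OSiEt3 | C=C1C[C@H](O[Si](C)(C)C(C)(C)C)[C@@]2(CC(=O)OC(C)(C)C)[C@@H](O[Si](CC)(CC)CC)/C=C(/C)CC[C@]12O | intermediate
16 | trans-fused hydroazulenol, C6 OH (6S drawn) | C=C1C[C@H](O[Si](C)(C)C(C)(C)C)[C@@]2(CC(=O)OC(C)(C)C)[C@@H](O)/C=C(/C)CC[C@]12O | intermediate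
17 | C6 cycloheptenone | C=C1C[C@H](O[Si](C)(C)C(C)(C)C)[C@@]2(CC(=O)OC(C)(C)C)C(=O)/C=C(/C)CC[C@]12O | intermediate
18 | 1,6-anti diol (6R) | C=C1C[C@H](O[Si](C)(C)C(C)(C)C)[C@@]2(CC(=O)OC(C)(C)C)[C@H](O)/C=C(/C)CC[C@]12O | intermediate
19 | tricyclic 6,12-lactone | C=C1C[C@H](O[Si](C)(C)C(C)(C)C)[C@@]25CC(=O)O[C@@H]2/C=C(/C)CC[C@]15O | intermediate
20 | C11 Mannich base of the lactone (C11 epimers) | C=C1C[C@H](O[Si](C)(C)C(C)(C)C)[C@@]25C(CN(C)C)C(=O)O[C@@H]2/C=C(/C)CC[C@]15O | intermediate
21 | C11 trimethylammoniomethyl lactone iodide | C=C1C[C@H](O[Si](C)(C)C(C)(C)C)[C@@]25C(C[N+](C)(C)C)C(=O)O[C@@H]2/C=C(/C)CC[C@]15O.[I-] | intermediate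
22 | alpha-methylene lactone | C=C1C[C@H](O[Si](C)(C)C(C)(C)C)[C@@]25C(=C)C(=O)O[C@@H]2/C=C(/C)CC[C@]15O | intermediate
23 | 11,13-epoxy lactone hydroazulenol (key-step precursor) | C=C1C[C@H](O[Si](C)(C)C(C)(C)C)[C@@]25[C@]3(CO3)C(=O)O[C@@H]2/C=C(/C)CC[C@]15O | intermediate
24 | 13-hydroxy-1-oxo germacranolide, C8 OTBS (key-step product) | C=C1C[C@H](O[Si](C)(C)C(C)(C)C)C2=C(CO)C(=O)O[C@@H]2/C=C(/C)CCC1=O | intermediate
25 | 8,13-dihydroxy-1-oxo germacranolide | C=C1C[C@H](O)C2=C(CO)C(=O)O[C@@H]2/C=C(/C)CCC1=O | intermediate
26 | 8,13-diacetoxy-1-oxo germacranolide | C=C1C[C@H](OC(C)=O)C2=C(COC(C)=O)C(=O)O[C@@H]2/C=C(/C)CCC1=O | intermediate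
27 | 8alpha,13-diacetoxy-1alpha-hydroxygermacra-4,7(11),10(14)-trien-6alpha,12-olide | C=C1C[C@H](OC(C)=O)C2=C(COC(C)=O)C(=O)O[C@@H]2/C=C(/C)CC[C@@H]1O | target

Total step count: 17. Longest linear sequence: 17 steps (1 to 27).

Steps most likely to fail

**Step 14 (labelled step).**
- What may go wrong: overlap between C1-C7 and the oxirane C11-O bond may stay too poor in the strained tricycle. The alkoxide would then persist and the glycidic lactone would be consumed by other base-induced pathways.
- The product may also be degraded when the C13 alkoxide abstracts a proton at C6 or C2 (epimerisation, transannular Michael addition).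
- Fallback: homolytic instead of heterolytic cleavage, which needs neither an oxirane nor a C11 stereocentre. It sets out from 22.
- PhI(OAc)2 and I2 in cyclohexane/CH2Cl2 under visible light turn the C1 hydroxyl into its hypoiodite. The alkoxyl radical undergoes beta-scission of C1-C7, the only cleavage that leads to a stabilised radical (allylic over C7, C11, C13 and conjugated to the lactone).
- Iodine transfer at the primary terminus gives the 13-iodo-1-oxo germacranolide F1. Silver-assisted hydrolysis (Ag2CO3, aqueous acetone) then gives 24, where the route is rejoined.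
- Alkoxyl radical fragmentation of fused tertiary carbinols to medium-ring ketones and hydrolysis of allylic iodides are established reactions.

**Step 13.**
- What may go wrong: poor facial selectivity in the ring closure of the peroxy enolate, since the bottom-face C8 silyloxy group also crowds the convex lactone face.
- Premature fragmentation followed by over-oxidation of the liberated enone is the second risk.
- Fallback: reagent control instead of substrate control. It sets out from 22.
- i-Bu2AlH (CH2Cl2, -78 °C to 0 °C) reduces the lactone to the 1,6,12-triol F2, a 2-substituted allylic alcohol.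
- Sharpless asymmetric epoxidation follows (Ti(Oi-Pr)4, D-(-)-diethyl tartrate, t-BuOOH, 4 A molecular sieves, CH2Cl2, -20 °C). This tartrate enantiomer turns allyl alcohol into (R)-glycidol, which here corresponds to oxygen on the C8 side, and it gives the 11,13-epoxy triol F3.
- Oxidative lactonisation of the primary C12 alcohol onto O6 (TEMPO, PhI(OAc)2, CH2Cl2) returns to 23.

**Step 6.**
- What may go wrong: competing conjugate addition to the exocyclic enone, sluggish addition to the neopentylic carbonyl, and erosion of facial selectivity by the bottom-face silyloxy group.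
- Fallback: chelation control instead of steric control. It sets out from 10.
- HF·pyridine removes the triethylsilyl group to give the beta-hydroxy enone F4.
- Excess Grignard reagent 12 (Et2O/CH2Cl2, -78 °C) first forms the C6 magnesium alkoxide, which chelates the C1 carbonyl oxygen and covers the top face. A second equivalent then adds from the bottom face and gives the 1,6-diol diene F5.
- Ring-closing metathesis under the conditions of step 7 returns to the route at 16 and saves the separate desilylation.

Further compounds
F1 | step 14 | 8alpha-(tert-butyldimethylsilyloxy)-13-iodo-1-oxogermacra-4,7(11),10(14)-trien-6alpha,12-olide | C=C1C[C@H](O[Si](C)(C)C(C)(C)C)C2=C(CI)C(=O)O[C@@H]2/C=C(/C)CCC1=O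
F2 | step 13 | 1,6,12-triol from reduction of 22 (C11=C13 retained) | C=C1C[C@H](O[Si](C)(C)C(C)(C)C)[C@@]2(C(=C)CO)[C@H](O)/C=C(/C)CC[C@]12O
F3 | step 13 | 11,13-epoxy-1,6,12-triol | C=C1C[C@H](O[Si](C)(C)C(C)(C)C)[C@@]2([C@@]3(CO)CO3)[C@H](O)/C=C(/C)CC[C@]12O
F4 | step 6 | C6 alcohol of the C10-methylene cyclopentanone | O=C1C(=C)C[C@H](O[Si](C)(C)C(C)(C)C)[C@@]1(CC(=O)OC(C)(C)C)[C@@H](O)C=C
F5 | step 6 | 1,6-diol diene | C=C1C[C@H](O[Si](C)(C)C(C)(C)C)[C@@](CC(=O)OC(C)(C)C)([C@@H](O)C=C)[C@]1(O)CCC(C)=C
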